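You asked for a quick number on the solvolysis product, so here are the flasks and what is asked.

common to all: first nucleophile 1.00 equiv; time 4.0 h
- zeta: substrate 0.30 M; second nucleophile 1.30 equiv (fed, over 3.0 h); temperature 50 °C; all else is in the flask from the start; the feed brings no volume worth counting
- eta: substrate 0.30 M (in portions, 3, over 3.0 h); second nucleophile 1.30 equiv; temperature 50 °C; first portion at the start, last at 3.0 h
- gamma: substrate 0.30 M (fed, over 3.0 h); second nucleophile 1.30 equiv; temperature 50 °C; all else is in the flask from the start; the feed brings no volume worth counting
- epsilon: substrate 0.30 M (fed, over 3.0 h); second nucleophile 1.30 equiv; the addition at 10 °C, then warmed to 50 °C; the feed brings no volume worth counting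

    substrate → intermediate (k1 = 0.0019 /s, Ea1 = 87.0 kJ/mol)
    first nucleophile + intermediate ⇌ target (K2 = 1.3 /M, k2 = 0.52 /M/s, Ea2 = 52.0 kJ/mol, ΔH2 = −40.0 kJ/mol)
    second nucleophile + intermediate → other capture product (k3 = 1.4 /M/s, Ea3 = 48.0 kJ/mol)
    intermediate → solvolysis product (k4 = 0.15 /s, Ea4 = 75.0 kJ/mol)
    crystals ⇌ target, rate k5*(cs5 - [target]) while solid is left; crystals form when [target] > cs5 (cs5 = 0.13 M, k5 = 0.050 /s)
    2 second nucleophile → homo dimer (k6 = 0.0061 /M/s, Ea6 = 74.0 kJ/mol)
    (constants at 50 °C)

- amounts and yields of target count crystals too
- two of one species on the left: rate k times its square, two consumed each time
- given per volume of solution although it is solid: crystals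
- the constants hold at 50 °C; other temperatures follow from the activation energies and enthalpies

1. the flask that comes out highest in amount of solvolysis product, in percent of the substrate charged; "all alike" if 1.5 percentage points covers them all (zeta / eta / gamma / epsilon / all alike)
2. amount of solvolysis product at the end, in percent of the substrate charged, zeta
3. amount of solvolysis product at the end, in percent of the substrate charged, eta
4. amount of solvolysis product at the end, in percent of the substrate charged, gamma
5. amount of solvolysis product at the end, in percent of the substrate charged, epsilon

- Follow one molecule of intermediate to its fork: solvolysis runs at the constant k4, capture at k3 times the second nucleophile. Call the ratio at 50 °C the even-odds level, 0.107 M, the inverse of the selectivity factor. The chance of solvolysis is 1/(1 + level met/even-odds level).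
- Ignore the first nucleophile at this fork at 50 °C, because target falls back at 0.400 /s, faster than solvolysis runs, so target works as a waiting room.
- Take zeta, where the substrate's mean life of 8.77 min is shorter than the feed. Let capture take what is fed during that one mean life, which leaves 93.7 % for solvolysis as an estimate.
- Now take the full charge of second nucleophile in gamma and eta, 0.390 M, whose first half-life by dimerisation is 3.50 min, shorter than the substrate's mean life. Counting dimerisation and leaving capture out, estimate it one mean life on at 0.111 M. Later estimate it by 1/(2 × k6 × time), so 0.0152 M at mid-feed and 0.00759 M at the end of the feed.
- Read gamma at mid-feed, which gives 87.6 %.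
- Average eta's portions at these three levels, which gives 76.7 %.
- Assume epsilon keeps its substrate and its whole charge of second nucleophile until warming, then meets the first level. That ignores dimer made in the cold, so treat it as a rough lower mark, not as a number for the flask: 49.0 %.
- Rank the four and commit to zeta.
- Set beside this your forecast: zeta highest, with 90 % for zeta, 80 % for eta, 85 % for gamma and 63 % for epsilon. It reasons that “epsilon loses least to solvolysis because the cold hold slows the dimerisation”. Its numbers differ from mine, but its order is the same.
- The flasks give 91.6 % for zeta, 79.0 % for eta, 89.4 % for gamma and 59.4 % for epsilon, so zeta stands highest, above the other three.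

Run the even-odds level at 50 °C backward: the end value of zeta corresponds to an average level met of 0.00981 M, and that of epsilon, part of whose course ran in the cold, to 0.0731 M, while the rate ratio in epsilon at 3.09 h, solvolysis over capture of 1.7, corresponds to 0.0640 M. The neighbour of epsilon with 0.780 equiv of second nucleophile ends at 65.1 %, which the same backward reckoning turns into an average level met of 0.0574 M.

The rate constants were set for the occasion; the rest is arithmetic.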